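**Retrosynthetic overview**

1. All three C6–C3 units of the target are eugenol 1; no protecting groups are used.
2. C9–O aryl ether bond: two-electron oxidation of 1 gives vinyl quinone methide 2, which the phenol oxygen of a second molecule of 1 captures at C9 to give aryl cinnamyl ether 3.
3. Key disconnection: the C3–C3a (lignan 8–5') and O1–C2 bonds, both made in one enantioselective oxidative cross-coupling of 3 with 1 through para-quinone methide 4.
4. Ring order: the benzene rings are bought; the dihydrofuran ring is the only ring formed and closes last, giving target 5 with C3 and then C2 set in that step.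

Assumption: the facial sense of induction in the new asymmetric step 2 cannot be predicted with certainty; whichever ligand antipode gives mainly the (2S,3R) product, as judged from the first run, is to be used.

**Route**

Step 1
Reactants: 1 eugenol (4-allyl-2-methoxyphenol), the molecule that is oxidised; 1 eugenol, a second molecule that serves as the O-nucleophile (5 equiv, excess recovered)
Product: 3 (E)-4-[3-(4-allyl-2-methoxyphenoxy)prop-1-en-1-yl]-2-methoxyphenol, via vinyl quinone methide 2 (not isolated)
Conditions: Ag2O (1.5 equiv), CH2Cl2 (0.02 M), rt, dark, 45 min; filter through Celite into 1 (5 equiv), Cs2CO3 (10 mol%), MeCN, 0 °C to rt, 2 h; AcOH quench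
Reagents that add atoms: eugenol 1 (the second molecule, which supplies the aryloxy half of 3), C=CCc1ccc(O)c(OC)c1
Why: Proposed new method: Ag2O removes two electrons and two protons from 1 (phenoxyl radical, then loss of the doubly activated benzylic/allylic hydrogen) to give the vinyl quinone methide 2, and after the silver is filtered off the eugenoxide formed from the second molecule of 1 adds to the extended quinone methide; O-addition is reversible through the free para-phenoxide, so the conjugated linear (E)-cinnamyl ether from 1,8-addition at C9 accumulates as the thermodynamic O-adduct; the closest known reaction types are the conjugate addition of water or methanol to this kind of vinyl quinone methide (giving coniferyl alcohol or its methyl ether) and the addition of phenoxides to lignin-type quinone methides; no stereocentre is formed.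

Step 2
Reactants: 3 (E)-4-[3-(4-allyl-2-methoxyphenoxy)prop-1-en-1-yl]-2-methoxyphenol; 1 eugenol (5 equiv, excess recovered)
Product: 5 4-[(2S,3R)-5-allyl-3-[(4-allyl-2-methoxyphenoxy)methyl]-7-methoxy-2,3-dihydro-1-benzofuran-2-yl]-2-methoxyphenol, via quinone methide 4 (not isolated)
Conditions: 1 (5 equiv), Fe(TRIP)3 = iron tris[3,3'-bis(2,4,6-triisopropylphenyl)-1,1'-binaphthyl-2,2'-diyl phosphate] (5 mol%, the enantiomer that delivers the (2S,3R) product), t-BuOOt-Bu (1.2 equiv), ClCH2CH2Cl/HFIP 4:1, 0 °C to rt; 3 added by syringe pump over 8 h
Reagents that add atoms: none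
Why: Proposed new method: the chiral trivalent-iron phosphate binds 1 as a chelating guaiacolate and the peroxide oxidises it to an iron-bound eugenoxyl radical, so the electron-rich C8 terminus of the 4-hydroxystyrene unit of 3 (free, or as its own phenoxyl radical as in the presumed biosynthesis) bonds to the ring carbon ortho to the Fe–O bond inside the chiral phosphate pocket, which selects the alkene face and fixes C3 as R; loss of one more electron and proton with re-aromatisation gives para-quinone methide 4, and 5-exo capture by the neighbouring phenol oxygen places the aryl group trans to the C3 substituent, setting C2 as S; the closest known reaction types are the racemic iron/peroxide oxidative [3+2] coupling of phenols with β-substituted styrenes to trans-2-aryl-2,3-dihydrobenzofurans, the classical achiral 8–5' oxidative coupling of coniferyl-type phenols, and the enantioselective oxidative coupling of 2-naphthols by chiral iron phosphate complexes.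

The enantiomeric excess of 5 is measured by chiral HPLC against the racemate, and the absolute configuration is assigned by circular dichroism.

**Compound list**

1 | eugenol (4-allyl-2-methoxyphenol) | C=CCc1ccc(O)c(OC)c1 | starting material
2 | 2-methoxy-4-(prop-2-en-1-ylidene)cyclohexa-2,5-dien-1-one (vinyl quinone methide of eugenol; mixture of isomers at the exocyclic double bond, geometry therefore not written) | C=CC=C1C=CC(=O)C(OC)=C1 | intermediate
3 | (E)-4-[3-(4-allyl-2-methoxyphenoxy)prop-1-en-1-yl]-2-methoxyphenol (coniferyl eugenyl ether) | C=CCc1ccc(OC/C=C/c2ccc(O)c(OC)c2)c(OC)c1 | intermediate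
4 | 4-[(2R)-3-(4-allyl-2-methoxyphenoxy)-2-(5-allyl-2-hydroxy-3-methoxyphenyl)propylidene]-2-methoxycyclohexa-2,5-dien-1-one (para-quinone methide; exocyclic double-bond geometry not fixed) | C=CCc1ccc(OC[C@H](C=C2C=CC(=O)C(OC)=C2)c2cc(CC=C)cc(OC)c2O)c(OC)c1 | intermediate
5 | 4-[(2S,3R)-5-allyl-3-[(4-allyl-2-methoxyphenoxy)methyl]-7-methoxy-2,3-dihydro-1-benzofuran-2-yl]-2-methoxyphenol (CNP0138854.1; trans) | C=CCc1ccc(OC[C@H]2c3cc(CC=C)cc(OC)c3O[C@@H]2c2ccc(O)c(OC)c2)c(OC)c1 | target

**Step count and risks**

Total step count: 2. Longest linear sequence: 2 steps (1 → 3 → 5). The route has only two steps, so both are named; step 2 is listed twice because it can fail in two unrelated ways, each with its own fallback.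

Risk 1, step 2 (enantioselectivity). The asymmetric induction is unproven; if the C8–C5' bond forms between free radicals outside the chiral pocket, 5 will be formed with low ee. Fallback: replace asymmetric catalysis by resolution. Setting out from 3 (with 1 in excess), the same slow-addition coupling is run with achiral FeCl3 (10 mol%) and t-BuOOt-Bu, giving the racemic trans-dihydrobenzofuran F1. Preparative chiral SFC (amylose tris(3,5-dimethylphenylcarbamate) phase, CO2/MeOH) then separates the enantiomers, and the (2S,3R) isomer, identified by circular dichroism, comes back to the route at 5.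

Risk 2, step 2 (chemoselectivity). Compound 3 is more easily oxidised than 1, so its 8–5' homodimer, 8–O–4' coupling, dehydrodieugenol or re-formation of 2 from 1 may outrun the cross-coupling. Fallback: mask the phenol of the alkene partner so that only 1 can give a phenoxyl radical. Setting out from 3, TBSCl/imidazole in DMF gives the silyl ether F2. Oxidative [3+2] coupling of 1 with F2 under the same chiral iron phosphate/t-BuOOt-Bu conditions gives the silyl-protected dihydrobenzofuran F3; this is now the plain phenol plus electron-rich styrene case, with trans ring closure onto the benzylic cation. TBAF buffered with AcOH in THF at 0 °C removes the silyl group and the sequence comes back to the route at 5.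

Risk 3, step 1. The vinyl quinone methide 2 may polymerise, eugenoxide may attack through carbon, or the branched 1,6-isomer may persist. Fallback: build the aryl cinnamyl ether by Mitsunobu etherification instead of quinone methide capture. Commercial ethyl ferulate is silylated (TBSCl, imidazole) to ethyl O-silylferulate F4. DIBAL in CH2Cl2 at −78 °C gives O-silylconiferyl alcohol F5. The fallback sets out from 1, which is coupled with F5 (PPh3, DIAD, THF, 0 °C) to give the silyl ether F2. TBAF/AcOH then frees the phenol and the sequence comes back to the route at 3.

**Further compounds**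

F1 | step 2 | racemic trans-4-[5-allyl-3-[(4-allyl-2-methoxyphenoxy)methyl]-7-methoxy-2,3-dihydro-1-benzofuran-2-yl]-2-methoxyphenol (1:1 mixture of the (2S,3R) and (2R,3S) enantiomers) | C=CCc1ccc(OC[C@H]2c3cc(CC=C)cc(OC)c3O[C@@H]2c2ccc(O)c(OC)c2)c(OC)c1.C=CCc1ccc(OC[C@@H]2c3cc(CC=C)cc(OC)c3O[C@H]2c2ccc(O)c(OC)c2)c(OC)c1
F2 | step 2 | tert-butyl{4-[(E)-3-(4-allyl-2-methoxyphenoxy)prop-1-en-1-yl]-2-methoxyphenoxy}dimethylsilane (TBS ether of 3) | C=CCc1ccc(OC/C=C/c2ccc(O[Si](C)(C)C(C)(C)C)c(OC)c2)c(OC)c1
F3 | step 2 | {4-[(2S,3R)-5-allyl-3-[(4-allyl-2-methoxyphenoxy)methyl]-7-methoxy-2,3-dihydro-1-benzofuran-2-yl]-2-methoxyphenoxy}(tert-butyl)dimethylsilane (TBS ether of 5) | C=CCc1ccc(OC[C@H]2c3cc(CC=C)cc(OC)c3O[C@@H]2c2ccc(O[Si](C)(C)C(C)(C)C)c(OC)c2)c(OC)c1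
F4 | step 1 | ethyl (E)-3-[4-(tert-butyldimethylsilyloxy)-3-methoxyphenyl]prop-2-enoate | CCOC(=O)/C=C/c1ccc(O[Si](C)(C)C(C)(C)C)c(OC)c1
F5 | step 1 | (E)-3-[4-(tert-butyldimethylsilyloxy)-3-methoxyphenyl]prop-2-en-1-ol | OC/C=C/c1ccc(O[Si](C)(C)C(C)(C)C)c(OC)c1
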